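The bicycle is cut across both rings at once: the lactone O–C4 bond and the C5–C6 bond of the 1,2-dioxane (ring atoms O–O, C3, C4, C5, C6; lactone C1, C2, C3, C4, O). In the key step a ketone-derived peroxycarbenium ion at C6 is attacked by a 2-propenyl group on C3 (Prins closure of the dioxane) and the tertiary C4 cation is captured by the C1 carboxyl group, which closes the γ-lactone. The step exploits the cis ring fusion: the carboxymethyl arm on C3 lies next to quaternary C4. The precursor is an acyclic mixed peroxyketal that joins the side-chain methyl ketone to a C1–C5 allylic peroxy acid.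

Key step: step 10

Atom numbers in the text are those of the target: C1 lactone carbonyl, C2, C3 (CH bearing O–O), C4 (quaternary, lactone O), C5, C6 (quaternary, O–O), C7–C14 side chain (C8 is the methyl-bearing centre).

Assumption: the ligand and amine antipodes named in steps 4 and 8 are those expected from the usual steric models of these catalysts; should either give the opposite sense, its enantiomer is used.

Step 1
Reactants: 1 hex-5-yn-1-ol; 2 benzyl bromide
Product: 4 (5E)-5-methyl-7-phenylhept-5-en-1-ol, via alkenylalane 3 (not isolated)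
Conditions: Me3Al (3 equiv), Cp2ZrCl2 (0.25 equiv), CH2Cl2, 0 °C to rt; then 2, Pd(PPh3)4 (5 mol %), THF, rt; aq. HCl
Reagents that add atoms: trimethylaluminium, C[Al](C)C
Why: Zirconium-catalysed Negishi carboalumination adds methyl and aluminium syn across the terminal alkyne with methyl on the internal carbon (the hydroxyl is carried as its aluminium alkoxide), and palladium-catalysed cross-coupling of the alkenylalane with the benzyl halide goes with retention, which fixes the E trisubstituted alkene.

Step 2
Reactants: 4 (5E)-5-methyl-7-phenylhept-5-en-1-ol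
Product: 5 (5E)-5-methyl-7-phenylhept-5-enal
Conditions: TEMPO (10 mol %), PhI(OAc)2 (1.1 equiv), CH2Cl2, rt
Reagents that add atoms: none
Why: Nitroxyl-catalysed (TEMPO) oxidation with the iodine-based co-oxidant stops at the aldehyde and does not touch the trisubstituted alkene.

Step 3
Reactants: 5 (5E)-5-methyl-7-phenylhept-5-enal; 6 1-(triphenyl-λ5-phosphanylidene)propan-2-one
Product: 7 (3E,8E)-8-methyl-10-phenyldeca-3,8-dien-2-one
Conditions: toluene, 80 °C
Reagents that add atoms: none
Why: Wittig olefination with the stabilised acetonyl ylide gives the E enone.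

Step 4
Reactants: 7 (3E,8E)-8-methyl-10-phenyldeca-3,8-dien-2-one
Product: 8 (4S,8E)-4,8-dimethyl-10-phenyldec-8-en-2-one
Conditions: MeMgBr (1.2 equiv), CuBr·SMe2 (5 mol %), (S)-1-[(R)-2-(diphenylphosphino)ferrocenyl]ethyldicyclohexylphosphine (6 mol %), t-BuOMe, −75 °C; aq. NH4Cl
Reagents that add atoms: methylmagnesium bromide, C[Mg]Br
Why: Copper-catalysed asymmetric conjugate addition of the Grignard reagent: the chiral ferrocenyl diphosphine–copper complex suppresses 1,2-addition and delivers methyl to the Si face of C4 of the enone, which sets the S centre that becomes C8 of the target.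

Step 5
Reactants: 8 (4S,8E)-4,8-dimethyl-10-phenyldec-8-en-2-one
Product: 9 (4S,8E)-2,2-dimethoxy-4,8-dimethyl-10-phenyldec-8-ene
Conditions: HC(OMe)3, MeOH, PPTS (cat.), rt
Reagents that add atoms: trimethyl orthoformate, COC(OC)OC; methanol, CO
Why: Acid-catalysed ketalisation driven by the orthoformate as water scavenger; the stereocentre and the alkene are not touched.

Step 6
Reactants: 9 (4S,8E)-2,2-dimethoxy-4,8-dimethyl-10-phenyldec-8-ene
Product: 10 (4S,8E)-2-hydroperoxy-2-methoxy-4,8-dimethyl-10-phenyldec-8-ene (both epimers at C2)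
Conditions: H2O2 (anhydrous, in Et2O), camphorsulfonic acid (cat.), 0 °C
Reagents that add atoms: hydrogen peroxide, OO
Why: Acid-catalysed perhydrolysis of the ketal (exchange of one methoxy group for hydrogen peroxide via the oxocarbenium ion) gives the α-methoxy hydroperoxide, whose new ketal centre is uncontrolled and is destroyed again in step 10.

Step 7
Reactants: 11 2-methylprop-2-enal (methacrolein); 12 (triphenyl-λ5-phosphanylidene)acetaldehyde
Product: 13 (2E)-4-methylpenta-2,4-dienal
Conditions: CH2Cl2, rt
Reagents that add atoms: none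
Why: Wittig olefination of the enal with the stabilised formylmethylene ylide gives the E dienal.

Step 8
Reactants: 10 (4S,8E)-2-hydroperoxy-2-methoxy-4,8-dimethyl-10-phenyldec-8-ene; 13 (2E)-4-methylpenta-2,4-dienal
Product: 14 (3R)-3-{[(4S,8E)-2-methoxy-4,8-dimethyl-10-phenyldec-8-en-2-yl]peroxy}-4-methylpent-4-enal (both epimers at the peroxyketal carbon)
Conditions: (R)-2-[diphenyl(trimethylsilyloxy)methyl]pyrrolidine (20 mol %), PhCO2H (20 mol %), toluene, −20 °C
Reagents that add atoms: none
Why: Enantioselective iminium-ion-catalysed oxa-Michael addition (peroxidation) of the hydroperoxide to C3 of the dienal: the hard oxygen nucleophile adds 1,4 and attacks the E,s-trans iminium ion on the face away from the diphenyl(silyloxy)methyl group of the (R)-amine, which sets R at C3, while the hindered α-methoxy hydroperoxide and the low temperature disfavour closure of the enamine to the epoxide.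

Step 9
Reactants: 14 (3R)-3-{[(4S,8E)-2-methoxy-4,8-dimethyl-10-phenyldec-8-en-2-yl]peroxy}-4-methylpent-4-enal
Product: 15 (3R)-3-{[(4S,8E)-2-methoxy-4,8-dimethyl-10-phenyldec-8-en-2-yl]peroxy}-4-methylpent-4-enoic acid (both epimers at the peroxyketal carbon)
Conditions: NaClO2, NaH2PO4/Na2HPO4 buffer (pH 6.5), 2-methylbut-2-ene, t-BuOH/H2O, 0 °C; used at once in step 10
Reagents that add atoms: sodium chlorite, [Na+].[O-]Cl=O
Why: Pinnick oxidation turns the aldehyde into the carboxylic acid; hypochlorite is scavenged by the added alkene, the peroxide is inert to chlorite and the near-neutral buffer spares the acid-labile peroxyketal.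

Step 10
Reactants: 15 (3R)-3-{[(4S,8E)-2-methoxy-4,8-dimethyl-10-phenyldec-8-en-2-yl]peroxy}-4-methylpent-4-enoic acid
Product: 18 plakortolide G, via peroxycarbenium ion 16 (not isolated), via dioxanyl cation 17 (not isolated)
Conditions: TMSOTf (20 mol %), 4 Å molecular sieves, CH2Cl2, −78 to −40 °C
Reagents that add atoms: none
Why: Proposed new method: the silyl triflate ionises the methoxy group of the peroxyketal to the peroxycarbenium ion 16, whose C6 is attacked by the terminal carbon of the 2-propenyl group in a chair-like, Markovnikov 6-endo Prins closure (C5–C6 bond, 1,2-dioxane ring), and the tertiary C4 cation 17 is captured at once by the carboxyl oxygen in a 5-exo closure (O–C4 bond, γ-lactone), so that only methanol is lost. The closest known reaction types are the Prins cyclisation of homoallylic alcohols with ketals that is terminated by an internal nucleophile, and the Lewis acid-mediated additions of alkenes and allylsilanes to peroxycarbenium ions. C4 is controlled by the tether: the carboxymethyl arm on C3 can reach only the adjacent face of the cation, so the lactone must be cis-fused. C6 is controlled by the chair transition state, in which the arm on C3 is equatorial and the peroxycarbenium ion has its larger CH2R group anti to the O–O bond; this should place CH2R equatorial and the methyl group axial, cis to the arm as in the target. The step needs ionisation of C–OMe in preference to O–O or allylic C3–O cleavage (low temperature, silyl Lewis acid), attack by the 1,1-disubstituted alkene in preference to the remote trisubstituted one (six-membered against eight-membered transition state), and capture of the cation before proton loss or a 1,2-hydride shift from C3 (five-membered neighbouring carboxyl group).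

Compound list

1 | hex-5-yn-1-ol | C#CCCCCO | starting material
2 | benzyl bromide | BrCc1ccccc1 | starting material
3 | alkenylalane, dimethyl{(1E)-6-[(dimethylalumanyl)oxy]-2-methylhex-1-en-1-yl}alumane | C/C(=C\[Al](C)C)CCCCO[Al](C)C | intermediate
4 | (5E)-5-methyl-7-phenylhept-5-en-1-ol | C/C(=C\Cc1ccccc1)CCCCO | intermediate
5 | (5E)-5-methyl-7-phenylhept-5-enal | C/C(=C\Cc1ccccc1)CCCC=O | intermediate
6 | 1-(triphenyl-λ5-phosphanylidene)propan-2-one | CC(=O)C=P(c1ccccc1)(c1ccccc1)c1ccccc1 | starting material
7 | (3E,8E)-8-methyl-10-phenyldeca-3,8-dien-2-one | C/C(=C\Cc1ccccc1)CCC/C=C/C(C)=O | intermediate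
8 | (4S,8E)-4,8-dimethyl-10-phenyldec-8-en-2-one | C/C(=C\Cc1ccccc1)CCC[C@H](C)CC(C)=O | intermediate
9 | (4S,8E)-2,2-dimethoxy-4,8-dimethyl-10-phenyldec-8-ene | C/C(=C\Cc1ccccc1)CCC[C@H](C)CC(C)(OC)OC | intermediate
10 | (4S,8E)-2-hydroperoxy-2-methoxy-4,8-dimethyl-10-phenyldec-8-ene, both epimers at C2 | C/C(=C\Cc1ccccc1)CCC[C@H](C)CC(C)(OC)OO | intermediate
11 | 2-methylprop-2-enal (methacrolein) | CC(=C)C=O | starting material
12 | (triphenyl-λ5-phosphanylidene)acetaldehyde | O=CC=P(c1ccccc1)(c1ccccc1)c1ccccc1 | starting material
13 | (2E)-4-methylpenta-2,4-dienal | CC(=C)/C=C/C=O | intermediate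
14 | (3R)-3-{[(4S,8E)-2-methoxy-4,8-dimethyl-10-phenyldec-8-en-2-yl]peroxy}-4-methylpent-4-enal, both epimers at the peroxyketal carbon | C/C(=C\Cc1ccccc1)CCC[C@H](C)CC(C)(OC)OO[C@H](CC=O)C(C)=C | intermediate
15 | (3R)-3-{[(4S,8E)-2-methoxy-4,8-dimethyl-10-phenyldec-8-en-2-yl]peroxy}-4-methylpent-4-enoic acid, both epimers at the peroxyketal carbon | C/C(=C\Cc1ccccc1)CCC[C@H](C)CC(C)(OC)OO[C@H](CC(=O)O)C(C)=C | intermediate
16 | peroxycarbenium ion formed from 15 by loss of methoxide (C6=O+–O–C3, CH2R anti to O–O) | C/C(=C\Cc1ccccc1)CCC[C@H](C)C/C(C)=[O+]/O[C@H](CC(=O)O)C(C)=C | intermediate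
17 | tertiary 1,2-dioxan-4-yl cation: 3-(carboxymethyl)-4,6-dimethyl-6-[(2S,6E)-2,6-dimethyl-8-phenyloct-6-en-1-yl]-1,2-dioxan-4-ylium, C3 and C6 as in 18 | C/C(=C\Cc1ccccc1)CCC[C@H](C)C[C@]1(C)C[C+](C)[C@@H](CC(=O)O)OO1 | intermediate
18 | plakortolide G, (3R,4aR,7aR)-3,4a-dimethyl-3-[(2S,6E)-2,6-dimethyl-8-phenyloct-6-en-1-yl]tetrahydro-3H-furo[3,2-c][1,2]dioxin-6(4H)-one | C/C(=C\Cc1ccccc1)CCC[C@H](C)C[C@]1(C)C[C@@]2(C)OC(=O)C[C@H]2OO1 | target

Total step count: 10. Longest linear sequence: 9 steps (steps 1 to 6, 8, 9 and 10, from hex-5-yn-1-ol).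

Steps most likely to fail

1. Step 10 (Proposed new method). What may go wrong: the peroxycarbenium ion may fragment (heterolysis of the O–O or the allylic C3–O bond) before the alkene reaches C6; the C5–C6 bond may form through both chair arrangements, so that facial selectivity at C6 is poor; the C4 cation may lose a proton or take a 1,2-hydride shift from C3 before the carboxyl group closes on it. Fallback with known reactions, which closes the two rings one at a time and still makes the O–C4 bond in a lactone closure: it sets out from 10 and comes back at 18. Hydroperoxide 10 is silylated (Et3SiCl, imidazole) to the triethylsilyl peroxyketal F1. Hosomi–Sakurai allylation of its peroxycarbenium ion with trimethyl(2-methylallyl)silane and SnCl4 gives the homoallylic silyl peroxide F2 (both C6 epimers). Cross-metathesis with but-3-enoic acid (second-generation Grubbs catalyst) gives the β,γ-unsaturated acid F3. Iodolactonisation (I2, NaHCO3, MeCN), 5-endo at the tertiary carbon, forms the O–C4 bond and gives the β-iodo lactone F4. Bu4NF then frees the hydroperoxide, and the basic medium eliminates HI to the butenolide and closes the dioxane by oxa-Michael addition, which can only give the cis-fused lactone. C4 and C6 are not controlled on this path, so 18 would have to be separated from its stereoisomers.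

2. Step 8. What may go wrong: closure of the β-peroxy enamine onto the O–O bond (epoxidation instead of peroxidation), addition of the hydroperoxide at the terminal carbon of the dienal (1,6), or retro-addition that erodes the enantiomeric purity at C3. Fallback, in which the C3–O bond is made by an ene reaction and the fragments are joined by ketal exchange: it sets out from 9 and comes back at 18. Commercial 4-methylpent-3-enoic acid is esterified with tert-butyl 2,2,2-trichloroacetimidate to tert-butyl 4-methylpent-3-enoate F5. Schenck ene reaction (O2, tetraphenylporphyrin, visible light) gives the racemic allylic hydroperoxide F6. Kinetic resolution by peroxidase-catalysed reduction (horseradish peroxidase, guaiacol) should leave the (R)-hydroperoxide F7, the other antipode being removed as the alcohol. PPTS-catalysed exchange of F7 with ketal 9 gives the mixed peroxyketal tert-butyl ester F8. Under the conditions of step 10 the tert-butyl ester captures the C4 cation with loss of 2-methylpropene and gives 18.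

3. Step 9. What may go wrong: loss of methanol from the acid-labile peroxyketal once the carboxylic acid is present, or β-elimination of the peroxide from the aldehyde, before the oxidation is complete. Fallback, in which the oxidation level is adjusted after ring formation: it sets out from 14 and comes back at 18. Aldehyde 14 is taken into the conditions of step 10; the formyl oxygen captures the C4 cation and the cyclic oxocarbenium ion takes up the released methanol, giving the bicyclic methyl lactol ether F9. Mild aqueous acid (AcOH, THF/H2O) gives the lactol F10, and TEMPO/PhI(OAc)2 oxidises it to the lactone 18.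

Further compounds

F1 | step 10 | triethyl{[(4S,8E)-2-methoxy-4,8-dimethyl-10-phenyldec-8-en-2-yl]peroxy}silane | C/C(=C\Cc1ccccc1)CCC[C@H](C)CC(C)(OC)OO[Si](CC)(CC)CC
F2 | step 10 | triethyl{[(6S,10E)-2,4,6,10-tetramethyl-12-phenyldodeca-1,10-dien-4-yl]peroxy}silane, both C4 epimers | C/C(=C\Cc1ccccc1)CCC[C@H](C)CC(C)(CC(C)=C)OO[Si](CC)(CC)CC
F3 | step 10 | (8S,12E)-4,6,8,12-tetramethyl-14-phenyl-6-[(triethylsilyl)peroxy]tetradeca-3,12-dienoic acid, 3E/3Z and both C6 epimers | C/C(=C\Cc1ccccc1)CCC[C@H](C)CC(C)(CC(C)=CCC(=O)O)OO[Si](CC)(CC)CC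
F4 | step 10 | 4-iodo-5-methyl-5-{(4S,8E)-2,4,8-trimethyl-10-phenyl-2-[(triethylsilyl)peroxy]dec-8-en-1-yl}oxolan-2-one, mixture of stereoisomers | C/C(=C\Cc1ccccc1)CCC[C@H](C)CC(C)(CC1(C)OC(=O)CC1I)OO[Si](CC)(CC)CC
F5 | step 8 | tert-butyl 4-methylpent-3-enoate | CC(C)=CCC(=O)OC(C)(C)C
F6 | step 8 | rac-tert-butyl 3-hydroperoxy-4-methylpent-4-enoate | CC(=C)C(OO)CC(=O)OC(C)(C)C
F7 | step 8 | tert-butyl (3R)-3-hydroperoxy-4-methylpent-4-enoate | CC(C)(C)OC(=O)C[C@@H](OO)C(C)=C
F8 | step 8 | tert-butyl (3R)-3-{[(4S,8E)-2-methoxy-4,8-dimethyl-10-phenyldec-8-en-2-yl]peroxy}-4-methylpent-4-enoate | C/C(=C\Cc1ccccc1)CCC[C@H](C)CC(C)(OC)OO[C@H](CC(=O)OC(C)(C)C)C(C)=C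
F9 | step 9 | (3R,4aR,7aR)-6-methoxy-3,4a-dimethyl-3-[(2S,6E)-2,6-dimethyl-8-phenyloct-6-en-1-yl]hexahydro-3H-furo[3,2-c][1,2]dioxine, both C6 epimers | C/C(=C\Cc1ccccc1)CCC[C@H](C)C[C@]1(C)C[C@@]2(C)OC(OC)C[C@H]2OO1
F10 | step 9 | (3R,4aR,7aR)-3,4a-dimethyl-3-[(2S,6E)-2,6-dimethyl-8-phenyloct-6-en-1-yl]hexahydro-3H-furo[3,2-c][1,2]dioxin-6-ol | C/C(=C\Cc1ccccc1)CCC[C@H](C)C[C@]1(C)C[C@@]2(C)OC(O)C[C@H]2OO1
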